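**Strategy**

The route rests on cutting ring B back to a 3,6-disubstituted 1,2-dithiin. The feature exploited is that S1' of ring B bridges C2' (bonded to ring A) and C5' (bonded to the alkyne), so both α-carbons map onto the two sulfur-bearing carbons of a cyclic disulfide. In one operation visible light opens the S–S bond, a new C–S bond closes the five-membered ring and PPh3 removes the surplus sulfur, giving the complete alkynyl bithiophene core. The precursor is the dithiin bearing the 5-(hydroxymethyl)thien-2-yl group at C6 and the 4-(isovaleroyloxy)but-1-ynyl chain at C3, made from a thienyl diynol by double thiolate addition, alkyne homologation and fluoride/iodine ring closure.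

Key step: step 11

Remark: ring A is the thiophene carrying the CH2O group and ring B the thiophene carrying the alkyne (primed locants).
Assumption: in step 5 the first thiolate is drawn as adding at the hydroxymethyl-bearing alkyne; the order of the two additions does not change the product.

**Route**

Step 1
Reactants: 1 thiophen-2-ylmethanol
Product: 2 tert-butyldimethyl(thiophen-2-ylmethoxy)silane
Conditions: TBSCl, imidazole, DMF, 0 °C → rt
Reagents that add atoms: tert-butyldimethylsilyl chloride, CC(C)(C)[Si](C)(C)Cl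
Why: Imidazole-mediated silyl ether formation masks the thienyl carbinol with a group that the later fluoride step removes together with the sulfur protecting groups.

Step 2
Reactants: 2 tert-butyldimethyl(thiophen-2-ylmethoxy)silane
Product: 4 tert-butyl[(5-iodothiophen-2-yl)methoxy]dimethylsilane, via 5-lithiothiophene 3 (not isolated)
Conditions: n-BuLi, THF, −78 °C; then I2, THF, −78 °C → rt
Reagents that add atoms: iodine, II
Why: Deprotonative lithiation at the only free α-position of the thiophene followed by iodinolysis (metalation–halogenation) should give the iodide regioselectively, the silyl ether being inert to n-BuLi at low temperature.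

Step 3
Reactants: 5 1,4-bis(trimethylsilyl)buta-1,3-diyne; 6 paraformaldehyde
Product: 8 5-(trimethylsilyl)penta-2,4-diyn-1-ol, via lithium diynide 7 (not isolated)
Conditions: MeLi·LiBr, THF, 0 °C → rt; then (CH2O)n, −78 °C → rt; H2O
Reagents that add atoms: none
Why: MeLi·LiBr cleaves one alkynyl C–Si bond of the bis-silyl diyne (silicon–lithium exchange) and the resulting lithium diynide undergoes 1,2-addition to formaldehyde to give the propargylic alcohol.

Step 4
Reactants: 4 tert-butyl[(5-iodothiophen-2-yl)methoxy]dimethylsilane; 8 5-(trimethylsilyl)penta-2,4-diyn-1-ol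
Product: 10 5-[5-({[tert-butyl(dimethyl)silyl]oxy}methyl)thiophen-2-yl]penta-2,4-diyn-1-ol, via penta-2,4-diyn-1-ol 9 (not isolated)
Conditions: PdCl2(PPh3)2 (cat.), CuI (cat.), K2CO3, MeOH–THF, degassed, rt, dark
Reagents that add atoms: none
Why: Carbonate in methanol removes the alkynyl silyl group and the terminal diyne so released is consumed at once by the reactive thienyl iodide in a one-pot desilylation–Sonogashira coupling, which keeps the concentration of the unstable diynol low while the primary silyl ether survives.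

Step 5
Reactants: 10 5-[5-({[tert-butyl(dimethyl)silyl]oxy}methyl)thiophen-2-yl]penta-2,4-diyn-1-ol; 11 2-(trimethylsilyl)ethanethiol
Product: 13 (2Z,4Z)-5-[5-({[tert-butyl(dimethyl)silyl]oxy}methyl)thiophen-2-yl]-2,5-bis{[2-(trimethylsilyl)ethyl]sulfanyl}penta-2,4-dien-1-ol, via enyne monosulfide 12 (not isolated)
Conditions: 11 (2.2 equiv), KOH (cat.), DMF, 0 °C → rt
Reagents that add atoms: none
Why: Base-catalysed nucleophilic thiol–yne addition to the conjugated diyne occurs at the two outer diyne carbons with anti stereochemistry, so each sulfur ends cis to the diene chain and the (2Z,4Z) geometry needed for later S–S closure is set by the trans delivery of RS and H.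

Step 6
Reactants: 13 (2Z,4Z)-5-[5-({[tert-butyl(dimethyl)silyl]oxy}methyl)thiophen-2-yl]-2,5-bis{[2-(trimethylsilyl)ethyl]sulfanyl}penta-2,4-dien-1-ol
Product: 14 (2Z,4Z)-5-[5-({[tert-butyl(dimethyl)silyl]oxy}methyl)thiophen-2-yl]-2,5-bis{[2-(trimethylsilyl)ethyl]sulfanyl}penta-2,4-dienal
Conditions: activated MnO2 (excess), CH2Cl2, rt
Reagents that add atoms: none
Why: Chemoselective MnO2 oxidation of the allylic alcohol should give the enal without touching the vinyl sulfides or the silicon groups.

Step 7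
Reactants: 14 (2Z,4Z)-5-[5-({[tert-butyl(dimethyl)silyl]oxy}methyl)thiophen-2-yl]-2,5-bis{[2-(trimethylsilyl)ethyl]sulfanyl}penta-2,4-dienal
Product: 15 tert-butyl({5-[(1Z,3Z)-6,6-dibromo-1,4-bis{[2-(trimethylsilyl)ethyl]sulfanyl}hexa-1,3,5-trien-1-yl]thiophen-2-yl}methoxy)dimethylsilane
Conditions: CBr4, PPh3, Zn dust, CH2Cl2, rt (ylide preformed); then 14, 0 °C → rt
Reagents that add atoms: carbon tetrabromide, BrC(Br)(Br)Br
Why: Corey–Fuchs dibromoolefination (Wittig reaction with Ph3P=CBr2) adds the carbon that becomes the alkyne terminus, and the zinc variant avoids Ph3PBr2, which could attack the silyl ether.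

Step 8
Reactants: 15 tert-butyl({5-[(1Z,3Z)-6,6-dibromo-1,4-bis{[2-(trimethylsilyl)ethyl]sulfanyl}hexa-1,3,5-trien-1-yl]thiophen-2-yl}methoxy)dimethylsilane; 16 oxirane
Product: 18 (5Z,7Z)-8-[5-({[tert-butyl(dimethyl)silyl]oxy}methyl)thiophen-2-yl]-5,8-bis{[2-(trimethylsilyl)ethyl]sulfanyl}octa-5,7-dien-3-yn-1-ol, via lithium acetylide 17 (not isolated)
Conditions: n-BuLi (2.2 equiv), THF, −78 → 0 °C; then BF3·OEt2, oxirane (THF solution), −78 °C; H2O
Reagents that add atoms: none
Why: The second stage of the Corey–Fuchs sequence (Br/Li exchange, α-elimination with 1,2-shift, deprotonation) gives the lithium acetylide, which opens oxirane under BF3·OEt2 activation (Yamaguchi-type epoxide alkynylation) at a temperature where the vinyl sulfides, silyl ether and thiophene are inert.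

Step 9
Reactants: 18 (5Z,7Z)-8-[5-({[tert-butyl(dimethyl)silyl]oxy}methyl)thiophen-2-yl]-5,8-bis{[2-(trimethylsilyl)ethyl]sulfanyl}octa-5,7-dien-3-yn-1-ol; 19 3-methylbutanoyl chloride
Product: 20 (5Z,7Z)-8-[5-({[tert-butyl(dimethyl)silyl]oxy}methyl)thiophen-2-yl]-5,8-bis{[2-(trimethylsilyl)ethyl]sulfanyl}octa-5,7-dien-3-yn-1-yl 3-methylbutanoate
Conditions: pyridine, DMAP (cat.), CH2Cl2, 0 °C
Reagents that add atoms: none
Why: DMAP-catalysed O-acylation of the unhindered primary homopropargylic alcohol with the acid chloride (nucleophilic acyl substitution) should install the isovalerate cleanly.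

Step 10
Reactants: 20 (5Z,7Z)-8-[5-({[tert-butyl(dimethyl)silyl]oxy}methyl)thiophen-2-yl]-5,8-bis{[2-(trimethylsilyl)ethyl]sulfanyl}octa-5,7-dien-3-yn-1-yl 3-methylbutanoate
Product: 22 4-{6-[5-(hydroxymethyl)thiophen-2-yl]-1,2-dithiin-3-yl}but-3-yn-1-yl 3-methylbutanoate, via bis(thiolate) 21 (not isolated)
Conditions: TBAF (1 M in THF, 4 equiv), THF, 0 °C → rt, dark; then I2, THF, 0 °C, dark
Reagents that add atoms: none
Why: Fluoride attacks all three silicon atoms, so each 2-(trimethylsilyl)ethyl sulfide fragments to ethene and a stabilized vinyl thiolate (fluoride-induced β-elimination) while the silyl ether is cleaved, and iodine then joins the two thiolates held close by the (Z,Z)-diene into the S–S bond (oxidative disulfide formation closing the 1,2-dithiin).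

Step 11
Reactants: 22 4-{6-[5-(hydroxymethyl)thiophen-2-yl]-1,2-dithiin-3-yl}but-3-yn-1-yl 3-methylbutanoate
Product: 25 4-[5'-(hydroxymethyl)-2,2'-bithiophen-5-yl]but-3-yn-1-yl 3-methylbutanoate, via enedithione 23 (not isolated), via dithiabicyclohexene 24 (not isolated)
Conditions: PPh3 (1.2 equiv), degassed CH2Cl2, hν (λ > 420 nm), rt
Reagents that add atoms: none
Why: Excitation of the visible band of the dithiin cleaves the S–S bond in an electrocyclic ring opening to the (Z)-enedithione 23, which recloses with formation of one C–S bond to the cis-fused thiirane 24, and PPh3 then abstracts the bridging sulfur so that ring B aromatizes. The closest known reaction type is the light-induced sulfur extrusion of thiarubrine-type 3,6-disubstituted 1,2-dithiins to 2,5-disubstituted thiophenes, the sulfur counterpart of the photochemical cyclohexadiene to hexatriene to bicyclo[3.1.0]hexene sequence, followed by the familiar phosphine desulfurization of a thiirane. Ring B closes when the sulfur of one thiocarbonyl attacks the carbon of the other, a five-membered closure that is 5-exo-trig in Baldwin terms, so the six-membered ring contracts to a five-membered one. No stereocenter is created in the product, since the two bridgehead centers of 24 are transient and disappear on aromatization. The step needs only chemoselective excitation, which the substrate secures because the dithiin alone absorbs above 420 nm while the esters, the alkyne, ring A and the bithiophene product absorb at shorter wavelength. Regiochemistry is not an issue because both possible thiiranes converge on the same thiophene.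

Step 12
Reactants: 25 4-[5'-(hydroxymethyl)-2,2'-bithiophen-5-yl]but-3-yn-1-yl 3-methylbutanoate; 26 3-methylbut-2-enoic acid
Product: 27 {5'-[4-(3-methylbutanoyloxy)but-1-yn-1-yl]-2,2'-bithiophen-5-yl}methyl 3-methylbut-2-enoate
Conditions: DCC, DMAP (cat.), CH2Cl2, 0 °C → rt
Reagents that add atoms: none
Why: Steglich esterification (carbodiimide activation with DMAP acyl transfer) acylates the thienyl carbinol under neutral conditions and avoids the acid chloride/amine combination, which can deconjugate a senecioyl unit through a vinylketene.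

**Compound list**

1 | thiophen-2-ylmethanol | OCc1cccs1 | starting material
2 | tert-butyldimethyl(thiophen-2-ylmethoxy)silane | CC(C)(C)[Si](C)(C)OCc1cccs1 | intermediate
3 | [5-({[tert-butyl(dimethyl)silyl]oxy}methyl)thiophen-2-yl]lithium | [Li]c1ccc(CO[Si](C)(C)C(C)(C)C)s1 | intermediate
4 | tert-butyl[(5-iodothiophen-2-yl)methoxy]dimethylsilane | CC(C)(C)[Si](C)(C)OCc1ccc(I)s1 | intermediate
5 | 1,4-bis(trimethylsilyl)buta-1,3-diyne | C[Si](C)(C)C#CC#C[Si](C)(C)C | starting material
6 | paraformaldehyde (formaldehyde source) | C=O | starting material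
7 | lithium 4-(trimethylsilyl)buta-1,3-diyn-1-ide | [Li]C#CC#C[Si](C)(C)C | intermediate
8 | 5-(trimethylsilyl)penta-2,4-diyn-1-ol | OCC#CC#C[Si](C)(C)C | intermediate
9 | penta-2,4-diyn-1-ol | OCC#CC#C | intermediate
10 | 5-[5-({[tert-butyl(dimethyl)silyl]oxy}methyl)thiophen-2-yl]penta-2,4-diyn-1-ol | OCC#CC#Cc1ccc(CO[Si](C)(C)C(C)(C)C)s1 | intermediate
11 | 2-(trimethylsilyl)ethanethiol | C[Si](C)(C)CCS | starting material
12 | (2Z)-5-[5-({[tert-butyl(dimethyl)silyl]oxy}methyl)thiophen-2-yl]-2-{[2-(trimethylsilyl)ethyl]sulfanyl}pent-2-en-4-yn-1-ol | OC/C(SCC[Si](C)(C)C)=C/C#Cc1ccc(CO[Si](C)(C)C(C)(C)C)s1 | intermediate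
13 | (2Z,4Z)-5-[5-({[tert-butyl(dimethyl)silyl]oxy}methyl)thiophen-2-yl]-2,5-bis{[2-(trimethylsilyl)ethyl]sulfanyl}penta-2,4-dien-1-ol | OC/C(SCC[Si](C)(C)C)=C/C=C(\SCC[Si](C)(C)C)c1ccc(CO[Si](C)(C)C(C)(C)C)s1 | intermediate
14 | (2Z,4Z)-5-[5-({[tert-butyl(dimethyl)silyl]oxy}methyl)thiophen-2-yl]-2,5-bis{[2-(trimethylsilyl)ethyl]sulfanyl}penta-2,4-dienal | O=C/C(SCC[Si](C)(C)C)=C/C=C(\SCC[Si](C)(C)C)c1ccc(CO[Si](C)(C)C(C)(C)C)s1 | intermediate
15 | tert-butyl({5-[(1Z,3Z)-6,6-dibromo-1,4-bis{[2-(trimethylsilyl)ethyl]sulfanyl}hexa-1,3,5-trien-1-yl]thiophen-2-yl}methoxy)dimethylsilane | BrC(Br)=C/C(SCC[Si](C)(C)C)=C/C=C(\SCC[Si](C)(C)C)c1ccc(CO[Si](C)(C)C(C)(C)C)s1 | intermediate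
16 | oxirane | C1CO1 | starting material
17 | [(3Z,5Z)-6-[5-({[tert-butyl(dimethyl)silyl]oxy}methyl)thiophen-2-yl]-3,6-bis{[2-(trimethylsilyl)ethyl]sulfanyl}hexa-3,5-dien-1-yn-1-yl]lithium | [Li]C#C/C(SCC[Si](C)(C)C)=C/C=C(\SCC[Si](C)(C)C)c1ccc(CO[Si](C)(C)C(C)(C)C)s1 | intermediate
18 | (5Z,7Z)-8-[5-({[tert-butyl(dimethyl)silyl]oxy}methyl)thiophen-2-yl]-5,8-bis{[2-(trimethylsilyl)ethyl]sulfanyl}octa-5,7-dien-3-yn-1-ol | OCCC#C/C(SCC[Si](C)(C)C)=C/C=C(\SCC[Si](C)(C)C)c1ccc(CO[Si](C)(C)C(C)(C)C)s1 | intermediate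
19 | 3-methylbutanoyl chloride | CC(C)CC(Cl)=O | starting material
20 | (5Z,7Z)-8-[5-({[tert-butyl(dimethyl)silyl]oxy}methyl)thiophen-2-yl]-5,8-bis{[2-(trimethylsilyl)ethyl]sulfanyl}octa-5,7-dien-3-yn-1-yl 3-methylbutanoate | CC(C)CC(=O)OCCC#C/C(SCC[Si](C)(C)C)=C/C=C(\SCC[Si](C)(C)C)c1ccc(CO[Si](C)(C)C(C)(C)C)s1 | intermediate
21 | bis(tetrabutylammonium) (1Z,3Z)-1-[5-(hydroxymethyl)thiophen-2-yl]-8-[(3-methylbutanoyl)oxy]octa-1,3-dien-5-yne-1,4-bis(thiolate) | CC(C)CC(=O)OCCC#C/C([S-])=C/C=C(\[S-])c1ccc(CO)s1.CCCC[N+](CCCC)(CCCC)CCCC.CCCC[N+](CCCC)(CCCC)CCCC | intermediate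
22 | 4-{6-[5-(hydroxymethyl)thiophen-2-yl]-1,2-dithiin-3-yl}but-3-yn-1-yl 3-methylbutanoate | CC(C)CC(=O)OCCC#CC1=CC=C(c2ccc(CO)s2)SS1 | intermediate
23 | (6Z)-8-[5-(hydroxymethyl)thiophen-2-yl]-5,8-bis(sulfanylidene)oct-6-en-3-yn-1-yl 3-methylbutanoate | CC(C)CC(=O)OCCC#CC(=S)/C=C\C(=S)c1ccc(CO)s1 | intermediate
24 | 4-{1-[5-(hydroxymethyl)thiophen-2-yl]-2,6-dithiabicyclo[3.1.0]hex-3-en-3-yl}but-3-yn-1-yl 3-methylbutanoate (racemic, ring fusion necessarily cis; one of two convergent regioisomers) | CC(C)CC(=O)OCCC#CC1=CC2SC2(c2ccc(CO)s2)S1 | intermediate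
25 | 4-[5'-(hydroxymethyl)-2,2'-bithiophen-5-yl]but-3-yn-1-yl 3-methylbutanoate | CC(C)CC(=O)OCCC#Cc1ccc(-c2ccc(CO)s2)s1 | intermediate
26 | 3-methylbut-2-enoic acid | CC(C)=CC(O)=O | starting material
27 | {5'-[4-(3-methylbutanoyloxy)but-1-yn-1-yl]-2,2'-bithiophen-5-yl}methyl 3-methylbut-2-enoate | CC(C)=CC(=O)OCc1ccc(-c2ccc(C#CCCOC(=O)CC(C)C)s2)s1 | target

**Count and risks**

Total step count: 12. Longest linear sequence: 11 steps (steps 1, 2 and 4 to 12, from thiophen-2-ylmethanol); step 3 is a one-step branch.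

Steps most likely to fail:

1. Step 11. Secondary photoreactions or polymerization of the excited dithiin and the enedithione may compete with ring contraction, or sulfur transfer may stay incomplete. The fallback introduces ring B preformed by cross-coupling and sets out from 4. Suzuki–Miyaura coupling of 4 with thiophen-2-ylboronic acid (Pd(PPh3)4, K2CO3, aqueous DME, 80 °C) should give tert-butyl(2,2'-bithiophen-5-ylmethoxy)dimethylsilane F1. Lithiation at the free α-position (n-BuLi, THF, −78 °C) and iodination should give tert-butyl[(5'-iodo-2,2'-bithiophen-5-yl)methoxy]dimethylsilane F2. Sonogashira coupling (PdCl2(PPh3)2, CuI, Et3N, THF, rt) with but-3-yn-1-yl 3-methylbutanoate F3, made from but-3-yn-1-ol and 19 (pyridine, CH2Cl2), should give 4-[5'-({[tert-butyl(dimethyl)silyl]oxy}methyl)-2,2'-bithiophen-5-yl]but-3-yn-1-yl 3-methylbutanoate F4. Desilylation with HF·pyridine (THF, 0 °C) comes back to the route at 25.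

2. Step 10. The basic fluoride medium may cleave or transfer the isovalerate before the dithiolate is oxidized, or unmasking of the two thiolates may stay incomplete. The fallback installs the ester only after the sulfur chemistry and sets out from 18. TBAF then I2, as in step 10, should give 4-{6-[5-(hydroxymethyl)thiophen-2-yl]-1,2-dithiin-3-yl}but-3-yn-1-ol F5, which carries no ester. Visible light with PPh3, as in step 11, should contract it to 4-[5'-(hydroxymethyl)-2,2'-bithiophen-5-yl]but-3-yn-1-ol F6. MnO2 (CH2Cl2, rt) should oxidize only the activated thienyl carbinol, giving 5'-(4-hydroxybut-1-yn-1-yl)-2,2'-bithiophene-5-carbaldehyde F7. Acylation of the remaining alcohol with 19 (pyridine, DMAP, CH2Cl2) should give 4-(5'-formyl-2,2'-bithiophen-5-yl)but-3-yn-1-yl 3-methylbutanoate F8. Reduction of the aldehyde with NaBH4 (MeOH–THF, 0 °C) comes back to the route at 25.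

3. Step 4. Oxidative homocoupling or decomposition of the terminal diynol released in situ may outrun the cross-coupling. The fallback builds the diyne by Cadiot–Chodkiewicz coupling and sets out from 4. Sonogashira coupling of 4 with ethynyltrimethylsilane (PdCl2(PPh3)2, CuI, Et3N, rt) should give tert-butyldimethyl({5-[(trimethylsilyl)ethynyl]thiophen-2-yl}methoxy)silane F9. K2CO3 in MeOH should give tert-butyl[(5-ethynylthiophen-2-yl)methoxy]dimethylsilane F10. Coupling of this alkyne with 3-bromoprop-2-yn-1-ol F11 (from prop-2-yn-1-ol, NBS, AgNO3 cat., acetone) under CuCl, NH2OH·HCl, n-BuNH2, MeOH–H2O, 0 °C comes back to the route at 10.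

**Further compounds**

F1 | step 11 | tert-butyl(2,2'-bithiophen-5-ylmethoxy)dimethylsilane | CC(C)(C)[Si](C)(C)OCc1ccc(-c2cccs2)s1
F2 | step 11 | tert-butyl[(5'-iodo-2,2'-bithiophen-5-yl)methoxy]dimethylsilane | CC(C)(C)[Si](C)(C)OCc1ccc(-c2ccc(I)s2)s1
F3 | step 11 | but-3-yn-1-yl 3-methylbutanoate | CC(C)CC(=O)OCCC#C
F4 | step 11 | 4-[5'-({[tert-butyl(dimethyl)silyl]oxy}methyl)-2,2'-bithiophen-5-yl]but-3-yn-1-yl 3-methylbutanoate | CC(C)CC(=O)OCCC#Cc1ccc(-c2ccc(CO[Si](C)(C)C(C)(C)C)s2)s1
F5 | step 10 | 4-{6-[5-(hydroxymethyl)thiophen-2-yl]-1,2-dithiin-3-yl}but-3-yn-1-ol | OCCC#CC1=CC=C(c2ccc(CO)s2)SS1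
F6 | step 10 | 4-[5'-(hydroxymethyl)-2,2'-bithiophen-5-yl]but-3-yn-1-ol | OCCC#Cc1ccc(-c2ccc(CO)s2)s1
F7 | step 10 | 5'-(4-hydroxybut-1-yn-1-yl)-2,2'-bithiophene-5-carbaldehyde | OCCC#Cc1ccc(-c2ccc(C=O)s2)s1
F8 | step 10 | 4-(5'-formyl-2,2'-bithiophen-5-yl)but-3-yn-1-yl 3-methylbutanoate | CC(C)CC(=O)OCCC#Cc1ccc(-c2ccc(C=O)s2)s1
F9 | step 4 | tert-butyldimethyl({5-[(trimethylsilyl)ethynyl]thiophen-2-yl}methoxy)silane | CC(C)(C)[Si](C)(C)OCc1ccc(C#C[Si](C)(C)C)s1
F10 | step 4 | tert-butyl[(5-ethynylthiophen-2-yl)methoxy]dimethylsilane | CC(C)(C)[Si](C)(C)OCc1ccc(C#C)s1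
F11 | step 4 | 3-bromoprop-2-yn-1-ol | OCC#CBr
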